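Left-handed substrate and left-handed product together hold 49.0% of the charge at the first reading of Saturday's run and 51.0% at its last, so within a scatter of 1.5 percentage points what leaves the one appears as the other.

| flask | left-handed substrate | right-handed substrate | solid reagent | free catalyst | remark |
|---|---|---|---|---|---|
| Saturday's | 0.14 M | 0.14 M | 0.80 equiv | 2.5 mol% | run made earlier |
| Sunday's | 0.22 M | 0.22 M | 0.80 equiv | 2.5 mol% | run made earlier |
| Monday's | 0.10 M | 0.10 M | 0.80 equiv | 1.2 mol% | run made earlier |
| flask | 0.10 M | 0.10 M | 0.800 equiv | 2.5 mol% |  |

| run | time / h | left-handed product / % | left-handed substrate / % |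
|---|---|---|---|
| Saturday's | 1.00 | 3 | 46 |
| Saturday's | 1.33 | 3 | 43 |
| Saturday's | 2.00 | 9 | 42 |
| Saturday's | 3.00 | 13 | 36 |
| Saturday's | 5.00 | 21 | 28 |
| Saturday's | 8.00 | 35 | 16 |
| Saturday's | 12.0 | 35 | 16 |
| Sunday's | 1.50 | 3 | 45 |
| Sunday's | 3.00 | 9 | 41 |
| Sunday's | 5.00 | 16 | 34 |
| Sunday's | 6.00 | 18 | 32 |
| Sunday's | 8.00 | 26 | 25 |
| Sunday's | 10.0 | 29 | 20 |
| Sunday's | 12.0 | 37 | 14 |
| Monday's | 1.00 | 3 | 49 |
| Monday's | 2.00 | 8 | 43 |
| Monday's | 3.00 | 8 | 38 |
| Monday's | 6.00 | 22 | 26 |
| Monday's | 12.0 | 34 | 15 |

(scatter of a reading: 1.5 percentage points)

- free catalyst is single-handed; left-handed substrate and right-handed substrate are mirror images of each other, charged as a racemate, each of them at the stated concentration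
- solid reagent is a solid; its amount is given per volume of the solution
- at the start none of the solid reagent is in solution
- what is bound to the catalyst counts as converted

* factor on the rate of making left-handed product when 5.0% of the left-handed substrate and right-handed substrate together are converted if free catalyst is charged twice over
* factor on the rate when 5.0% of the left-handed substrate and right-handed substrate together are converted if free catalyst is charged at 12 mol% instead

In the first instants, substrate held on the catalyst already counts as converted, so the flask's mark is partly met before any turnover. Taking one substrate per catalyst, the reckoning is: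

mark = 0.0100 M; catalyst = 0.00250 M; share = 0.250

This is the binding share: catalyst charged over substrate converted at the mark.

In the middle, the reagent must dissolve, since none is in solution at the start. Saturday's left-handed product gains 0.0128 M h⁻¹ between 1.00 h and 8.00 h.

At the end, the solid reagent, the limiting reagent, allows 40.0% of the charge to react. Saturday's left-handed product halts at 35%.

Doubled catalyst raises the share to 0.500, so the mark should come sooner, with less reagent dissolved. At 12 mol% the share is 1.20, above one, so binding can cover most of the mark early. These shares say how the mark is met, not how fast product forms there, so the reckoning here sets no figure on either factor.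

The forecast gives 1.25 (1.1 to 1.5) and 1.45 (1.15 to 2), “assuming the dissolution limit holds”.

    solid reagent ⇌ partner, rate k1*(cs1 - [partner]) while solid is left; crystals form when [partner] > cs1 (solubility = 32.0 mM, k = 1.50 × 10⁻⁴ s⁻¹)
    partner + catalyst intermediate A → free catalyst + left-handed product (k = 0.290 M⁻¹ s⁻¹)
    free catalyst + left-handed substrate ⇌ catalyst intermediate A (K = 36.0 M⁻¹, k = 1.40 M⁻¹ s⁻¹)
    partner + catalyst intermediate B → free catalyst + right-handed product (k = 0.130 M⁻¹ s⁻¹)
    free catalyst + right-handed substrate ⇌ catalyst intermediate B (K = 6.60 M⁻¹, k = 1.50 M⁻¹ s⁻¹)

The flask makes left-handed product at 0.0110 M h⁻¹ at the mark, reached at 0.970 h; doubled catalyst gives a factor of 1.16, and 12 mol% gives 0.758, a fall. At 1.00 h the flask holds 65.4% of its catalyst as catalyst intermediate A and 13.7% as catalyst intermediate B, together 79.0%. The binding share then puts 19.8% of the flask's mark on the catalyst. With that same bound fraction, the 12 mol% charge holds 94.8% of its mark on the catalyst.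

(The readings come from a simulation from invented constants; scatter was added.)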